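## The problem

Compound 15 is a diarylmethane, C24H30O8: two fully substituted benzene rings joined by one CH2 group, with no stereocentre and no ring to close. The ring atoms are labelled as follows. Ring A carries butyryl at A1, OH at A2, CH3 at A3, OH at A4, the bridge at A5 and OH at A6. Ring B carries the bridge at B1, OH at B2, CH3 at B3, OCH3 at B4, butyryl at B5 and OH at B6.

A synthesis has to join two different, very nucleophilic phloroglucinol rings through one carbon without forming the two symmetric dimers. It also has to place a single methyl ether on one of six ring oxygens, at B4, para to the bridge and next to the B3 methyl group. As there is no stereocentre, nothing needs stereocontrol; the only stereogenic carbon on the way is a carbinol that is reduced to the bridge.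

Three elements are fragile. The bridge of methylene-linked phloroglucinols is cut and re-joined by strong acid and by base, which scrambles the halves. The free polyphenol oxidises in air. The B4 ether lies ortho to a ketone, where chelating Lewis acids such as AlCl3 or BCl3 remove methyl groups.

The feature that invites a late double acylation is that, once bridge, methyl groups and oxygens are in place, A1 and B5 are the only ring carbons still bearing hydrogen. Each has a phenolic oxygen as neighbour (A2 and A6 for A1, B6 for B5), so a butyryl group parked on oxygen has exactly one carbon per ring to move to.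

## Retrosynthesis

**15 from 14.** The three O-acyl bonds left over from the key step are cut first. This is a deprotection only: tributyrate 14 has the full carbon skeleton, and the forward reaction must cleave aryl esters without disturbing the two aryl ketones, the B4 ether or the bridge.

**14 from 12.** The two aryl–carbonyl bonds, A1–C(=O) and B5–C(=O), are cut and each butyryl group is returned to a ring oxygen, giving pentabutyrate 12. Two neighbouring cuts were weighed.
- Direct C-acylation of the free pentaphenol 11 would put the most electron-rich, most easily cleaved form of the bridge into an acidic medium.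
- Acylating each ring before the bridge is made would require union of two different acyl monomers by a one-carbon electrophile, which is statistical, and would require methylation of the most hindered, chelated phenol of the ring B monomer.

Precursor 12 is simpler by two ketones, has no free or chelated phenol, and should be stable to air and chromatography. The forward reaction must move one acyl group per ring from oxygen to carbon without opening the bridge or the B4 ether.

**12 from 9 by way of 11.** The five ester bonds are cut to give pentaphenol 11 and butyric anhydride 10, and the three ring A phenols are traced back to the methoxymethyl ethers of 9. Phenol 11 is the most sensitive compound of the route and is therefore planned as a species that is formed and acylated in one operation.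

**9 from 8.** The benzylic C–H bond of the bridge is replaced by C–OH and the two ring B phenols by benzyl ethers, giving carbinol 8. One hydrogenolysis should undo all three changes under neutral conditions, which the methoxymethyl ethers of ring A tolerate.

**8 from 7 and 5.** The bond between A5 and the bridge carbon is cut, giving aryllithium 7 and aldehyde 5.
- Ring A is chosen as the nucleophile because its precursor 6 is symmetric: its two ring C–H positions are equivalent and each lies between two directing acetal ethers, so metalation has no regiochemical choice.
- Ring B is chosen as the electrophile because its formyl group does double duty: it becomes the bridge carbon, and it makes one of the three phenols (the one para to it) chemically unique.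
- The opposite polarity would need a ring B arene in which one of two equivalent ortho phenols of 1 is methylated, and a metalation that chooses between two doubly flanked positions.
- A cationic benzylation of an unprotected ring is shorter but prone to over-alkylation.

The forward step must add a hindered aryllithium to a doubly ortho-substituted, non-enolisable aldehyde.

**5 and 6 from 1.** Both halves go back to the same commercial phenol 1. Aldehyde 5 comes from 4 by benzylation; 4 comes from 3 by methylation of the only phenol not ortho to the formyl group; 3 comes from 1 by formylation at one of its two equivalent free carbons. Ether 6 comes from 1 by threefold acetal protection and gives 7 on deprotonation.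

## Roads not taken

**Alternative 1:** Ring B is taken apart along B2–B3 and B4–B5 (to an alkyne) and B1–B2 (electrocyclic closure). The forward step is a Danheiser benzannulation. Cyclobutenone A1, which carries the complete benzyl-protected ring A on its saturated carbon, is heated with ynol ether A2. The vinylketene from four-electron ring opening adds the alkyne, the new cyclobutenone opens again, and the dienylketene closes by six-electron electrocyclisation to phenol A3.
- Merits: the place of the methyl ether is written into A2, the B2 and B6 oxygens arrive differentiated, and ring A already has its ketone. In certainty about the B4 ether this road is better than the chosen one. The chosen plan depends on a selective phenol methylation (step 2) and sets against this the acidity difference between para and ortho phenols and a chelation-based fallback.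
- Weak points: A1 is a heat- and base-sensitive alkoxycyclobutenone whose preparation with a whole protected acylphloroglucinol attached would by itself outlast the chosen route. A2 is volatile and must be prepared. A3 still has hydrogen at B5, so a C-butyrylation of ring B is still owed, in the presence of benzyl ethers that migrate under Lewis acids.
- Comparison: the chosen plan builds no ring that is available as a phenol and forms both ketones in one step.

**Alternative 2:** The cut is B1–B6. Pyrone A4, with the ring A unit on a two-carbon chain at its 6-position, is heated with NaOMe or Mg(OMe)2 in methanol. The lactone opens to a methoxy keto enoate, the ketone α-carbon that bears the ring A benzyl group adds to the ester, and the cyclic dione aromatises to resorcinol A5.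
- Merits: the enol ether carbon is never touched, so the ether is locked at B4. Both ring B phenols emerge free, and the reagents are cheap. As in alternative 1, the regiochemistry of the ether is more secure than in the chosen plan.
- Weak points: the carbanion required is the least acidic one of a vinylogous keto ester, and it must attack an ester deactivated by the methoxy enol ether, in competition with reclosure to the pyrone. Hot methoxide also meets the enolisable butyryl ketone of ring A. A4 must be made by homologating a pyrone with a labile ring A benzylic electrophile. A5, like A3, lacks the B5 ketone.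
- Comparison: the chosen plan avoids the de novo ring and the extra acylation, at the price of one selective methylation.

**Alternative 3:** The cut is A1–A6: ring A is unfolded into triketo ester A6. With Mg(OMe)2 in methanol the chelated carbanion of the CH2 between the two terminal ketones attacks the ester, and the cyclic trione enolises to acylphloroglucinol A7, which is 15 with the B2 and B6 oxygens benzylated.
- Merits: ring A arrives with its butyryl group and three free phenols, no Lewis acid meets the bridge, and A7 is one neutral hydrogenolysis from 15. At the end of the route this road is better than the chosen one, which needs an acid step and a base step on the bridged system.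
- Weak points: A6 is a 2,4-disubstituted trioxo ester. Such chains are hard to assemble regiochemically and exist as mixtures of enols and stereoisomers. They can close through oxygen to pyrones or by aldol condensation to resorcinols, the more so as the ester sits beside a carbon carrying the bulky ring B benzyl group. Ring B of A6 must already hold the B4 ether and the B5 ketone, so the selective methylation and a C-acylation return.
- Comparison: the chosen plan sets against the more elegant ending a short convergent access to both rings from 1 and a precedented acyl migration.

Key step: step 8

## Route

Remark on the chemistry: carbinol 8 is a racemate whose stereocentre is erased in step 6. Compound 14 is written as the ortho-migration isomer; its positional isomers (free phenol at A6 or A4 in place of A2, or at B2 in place of B6) would be carried on with it, since step 9 converges them.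

Step 1
Reactants: 1 2,4,6-trihydroxytoluene
Product: 3 2,4,6-trihydroxy-3-methylbenzaldehyde, via aryl iminium chloride 2 (not isolated)
Conditions: POCl3 (1.1 equiv), DMF, EtOAc, 0 °C → rt; then H2O, 50 °C
Reagents that add atoms: N,N-dimethylformamide, CN(C)C=O (formyl carbon); water, O (carbonyl oxygen)
Why: Vilsmeier–Haack formylation of a phloroglucinol; the two free ring carbons of 1 are equivalent, and the iminium group of 2 deactivates the ring against a second attack, so hydrolysis should give one aldehyde.

Step 2
Reactants: 3 2,4,6-trihydroxy-3-methylbenzaldehyde
Product: 4 2,6-dihydroxy-4-methoxy-3-methylbenzaldehyde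
Conditions: Me2SO4 (1.0 equiv), K2CO3 (1.0 equiv), acetone, 0 °C → rt
Reagents that add atoms: dimethyl sulfate, COS(=O)(=O)OC
Why: Williamson O-methylation with one equivalent of base and electrophile; the phenol para to the formyl group is the most acidic and is not hydrogen-bonded, whereas the two ortho phenols are chelated or hindered, which is the known selectivity of 2,4,6-trihydroxyaryl carbonyl compounds.

Step 3
Reactants: 4 2,6-dihydroxy-4-methoxy-3-methylbenzaldehyde
Product: 5 2,6-bis(benzyloxy)-4-methoxy-3-methylbenzaldehyde
Conditions: BnBr (2.5 equiv), K2CO3, DMF, 60 °C
Reagents that add atoms: benzyl bromide, BrCc1ccccc1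
Why: Williamson etherification; excess reagent and warming should overcome the chelation of the ortho phenols, and the formyl group makes the ring too electron-poor for C-benzylation.

Step 4
Reactants: 1 2,4,6-trihydroxytoluene
Product: 6 1,3,5-tris(methoxymethoxy)-2-methylbenzene
Conditions: MOMCl (4 equiv), i-Pr2NEt, CH2Cl2, 0 °C → rt
Reagents that add atoms: chloromethyl methyl ether, COCCl
Why: Acetal protection of phenols; the hard oxocarbenium-type electrophile reacts at oxygen and not at the ring carbons, as is standard for phloroglucinols.

Step 5
Reactants: 6 1,3,5-tris(methoxymethoxy)-2-methylbenzene; 5 2,6-bis(benzyloxy)-4-methoxy-3-methylbenzaldehyde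
Product: 8 rac-[2,6-bis(benzyloxy)-4-methoxy-3-methylphenyl][3-methyl-2,4,6-tris(methoxymethoxy)phenyl]methanol, via aryllithium 7 (not isolated)
Conditions: n-BuLi (1.05 equiv), THF, 0 °C; then 5, THF, −78 → 0 °C; then H2O
Reagents that add atoms: none
Why: Directed ortho-metalation followed by 1,2-addition; both ring C–H positions of 6 are equivalent and flanked by two chelating acetal ethers, and 5 has no α-hydrogen to lose. The new carbinol centre forms as a racemate and is removed in step 6; the acid-labile carbinol would be purified on base-washed silica.

Step 6
Reactants: 8 rac-[2,6-bis(benzyloxy)-4-methoxy-3-methylphenyl][3-methyl-2,4,6-tris(methoxymethoxy)phenyl]methanol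
Product: 9 5-methoxy-4-methyl-2-{[3-methyl-2,4,6-tris(methoxymethoxy)phenyl]methyl}benzene-1,3-diol
Conditions: H2 (1 atm), Pd/C, EtOAc–MeOH, rt
Reagents that add atoms: none
Why: Hydrogenolysis of the two benzyl ethers and of the doubly benzylic, highly electron-rich C–OH bond; the freed ortho phenols open a path through an ortho-quinone methide that Pd/C and H2 reduce, and the acetal ethers are stable under these neutral conditions.

Step 7
Reactants: 9 5-methoxy-4-methyl-2-{[3-methyl-2,4,6-tris(methoxymethoxy)phenyl]methyl}benzene-1,3-diol; 10 butyric anhydride
Product: 12 2-{[2,6-bis(butanoyloxy)-4-methoxy-3-methylphenyl]methyl}-4-methylbenzene-1,3,5-triyl tributanoate (pentabutyrate), via pentaphenol 11 (not isolated)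
Conditions: HCl (1 M in MeOH), rt → 40 °C, argon; evaporate; then 10 (excess), pyridine, DMAP (cat.), CH2Cl2, 0 °C → rt
Reagents that add atoms: butyric anhydride (10), CCCC(=O)OC(=O)CCC
Why: Acid-catalysed acetal methanolysis, then DMAP-catalysed O-acylation of all five phenols, including the two hindered ones beside the bridge. Dilute acid at or below 40 °C and direct acylation of the crude phenol keep 11 away from air and from prolonged acid.

Step 8
Reactants: 12 pentabutyrate
Product: 14 2-{[3-butanoyl-6-(butanoyloxy)-2-hydroxy-4-methoxy-5-methylphenyl]methyl}-4-butanoyl-5-hydroxy-6-methylbenzene-1,3-diyl dibutanoate (tributyrate of 15 with free OH at A2 and B6), via bis(difluoroboron) chelate 13 (not isolated)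
Conditions: BF3·OEt2 (8 equiv), ClCH2CH2Cl, 70 °C; then EtOH–H2O, 50 °C
Reagents that add atoms: none
Why: Twofold Lewis acid Fries rearrangement, the known route from phloroglucinol esters to acylphloroglucinols. BF3 binds an ester carbonyl, the aryl O–acyl bond ionises to an aryloxyboron species and a butyrylium ion pair, and the acylium attacks the only ring carbon that still bears hydrogen, A1 in ring A and B5 in ring B, each ortho or para to every oxygen of its ring. Loss of the proton and formation of a six-membered O–BF2–O chelate between the new ketone and the neighbouring ring oxygen (A2 or A6; B6) give 13 and take the product out of further acyl exchange. No carbocycle is closed and no stereocentre is formed. Site selectivity needs no control because each ring offers one C–H, and acyl transfer between molecules or from a remote ester gives only positional isomers of 14 that converge in step 9. The bridge should survive because both rings stay ester-deactivated until they are acylated and ketone-deactivated afterwards, so ipso attack at A5 or B1 finds no electron-rich ring. The B4 ether should survive because BF3 is a poor ether-cleaving acid and the ketone oxygen beside it is engaged in the chelate with the B6 oxygen, not with the methoxy oxygen. Warm aqueous ethanol then hydrolyses the B–O bonds and releases 14.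

Step 9
Reactants: 14 tributyrate
Product: 15 1-{3-[(3-butanoyl-2,6-dihydroxy-4-methoxy-5-methylphenyl)methyl]-2,4,6-trihydroxy-5-methylphenyl}butan-1-one
Conditions: K2CO3 (4 equiv), MeOH, 0 °C, argon; then 1 M HCl
Reagents that add atoms: none
Why: Base-mediated transesterification of aryl esters to methyl butanoate; aryl ketones and the methyl ether are inert. A short reaction at 0 °C under argon with prompt acidification is meant to keep the phenoxide of the bridged product from fragmenting.

## Compound list

1 | 2,4,6-trihydroxytoluene (2-methylbenzene-1,3,5-triol) | Cc1c(O)cc(O)cc1O | starting material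
2 | dimethyl[(2,4,6-trihydroxy-3-methylphenyl)methylidene]ammonium chloride | C[N+](C)=Cc1c(O)c(C)c(O)cc1O.[Cl-] | intermediate
3 | 2,4,6-trihydroxy-3-methylbenzaldehyde | O=Cc1c(O)c(C)c(O)cc1O | intermediate
4 | 2,6-dihydroxy-4-methoxy-3-methylbenzaldehyde | O=Cc1c(O)c(C)c(OC)cc1O | intermediate
5 | 2,6-bis(benzyloxy)-4-methoxy-3-methylbenzaldehyde | O=Cc1c(OCc2ccccc2)c(C)c(OC)cc1OCc1ccccc1 | intermediate
6 | 1,3,5-tris(methoxymethoxy)-2-methylbenzene | Cc1c(OCOC)cc(OCOC)cc1OCOC | intermediate
7 | [3-methyl-2,4,6-tris(methoxymethoxy)phenyl]lithium | [Li]c1c(OCOC)cc(OCOC)c(C)c1OCOC | intermediate
8 | rac-[2,6-bis(benzyloxy)-4-methoxy-3-methylphenyl][3-methyl-2,4,6-tris(methoxymethoxy)phenyl]methanol | COCOc1cc(OCOC)c(C(O)c2c(OCc3ccccc3)c(C)c(OC)cc2OCc2ccccc2)c(OCOC)c1C | intermediate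
9 | 5-methoxy-4-methyl-2-{[3-methyl-2,4,6-tris(methoxymethoxy)phenyl]methyl}benzene-1,3-diol | COCOc1cc(OCOC)c(Cc2c(O)c(C)c(OC)cc2O)c(OCOC)c1C | intermediate
10 | butyric anhydride | CCCC(=O)OC(=O)CCC | starting material
11 | 2-[(2,6-dihydroxy-4-methoxy-3-methylphenyl)methyl]-4-methylbenzene-1,3,5-triol | Cc1c(O)cc(O)c(Cc2c(O)c(C)c(OC)cc2O)c1O | intermediate
12 | 2-{[2,6-bis(butanoyloxy)-4-methoxy-3-methylphenyl]methyl}-4-methylbenzene-1,3,5-triyl tributanoate | CCCC(=O)Oc1cc(OC(=O)CCC)c(Cc2c(OC(=O)CCC)c(C)c(OC)cc2OC(=O)CCC)c(OC(=O)CCC)c1C | intermediate
13 | bis(difluoroboron) chelate of 14 (one BF2 between the A1 ketone oxygen and the A2 oxygen, one between the B5 ketone oxygen and the B6 oxygen) | CCCC1=[O+][B-](F)(F)Oc2c(C)c(OC(=O)CCC)c(Cc3c(OC(=O)CCC)c(C)c(OC)c4C(CCC)=[O+][B-](F)(F)Oc34)c(OC(=O)CCC)c12 | intermediate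
14 | 2-{[3-butanoyl-6-(butanoyloxy)-2-hydroxy-4-methoxy-5-methylphenyl]methyl}-4-butanoyl-5-hydroxy-6-methylbenzene-1,3-diyl dibutanoate | CCCC(=O)c1c(O)c(C)c(OC(=O)CCC)c(Cc2c(OC(=O)CCC)c(C)c(OC)c(C(=O)CCC)c2O)c1OC(=O)CCC | intermediate
15 | 1-{3-[(3-butanoyl-2,6-dihydroxy-4-methoxy-5-methylphenyl)methyl]-2,4,6-trihydroxy-5-methylphenyl}butan-1-one | CCCC(=O)c1c(O)c(C)c(O)c(Cc2c(O)c(C)c(OC)c(C(=O)CCC)c2O)c1O | target

## Step count and risks

Total: 9 steps. Longest linear sequence: 8 steps (steps 1, 2, 3, 5, 6, 7, 8 and 9 from 1); step 4 is the one-step branch to 6.

**Step 8 (key step).** What may go wrong: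
- Acid-induced scission and re-formation of the bridge, by ipso attack of a proton or of the acylium ion at A5 or B1, with exchange of the two halves.
- Slow acyl transfer on ring A, which has no ether donor.
- Chelation-assisted loss of the B4 methyl group if the reaction has to be forced.

Fallback: a photochemical Fries rearrangement of 12 (254 nm, degassed MeCN). Homolysis of the aryl O–CO bond and recombination of the caged aryloxyl and butyryl radicals at the free ortho or para carbon would form the same two C–C bonds with no acid present. It sets out from 12 and comes back to the route at 14; no new compound arises (F0).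

**Step 2.** What may go wrong: incomplete discrimination between the para phenol and the unhindered ortho phenol, giving methylation at the wrong oxygen or double methylation.

Fallback: exhaustive methylation of 3 (Me2SO4 in excess, K2CO3, acetone, reflux) to 2,4,6-trimethoxy-3-methylbenzaldehyde F1, then excess BCl3 in CH2Cl2. BCl3 cleaves only methyl ethers that can chelate to the formyl oxygen, that is the two ortho ones, and leaves the para ether. The fallback sets out from 3 and returns at 4.

**Step 5.** What may go wrong: slow addition of the hindered aryllithium to the doubly ortho-substituted aldehyde, so that proton abstraction from a benzylic OCH2 group or hydride-transfer reduction of the aldehyde competes.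

Fallback: a change from carbanion to cation chemistry. NaBH4 in MeOH reduces 5 to [2,6-bis(benzyloxy)-4-methoxy-3-methylphenyl]methanol F2. Its strongly stabilised benzylic cation (Sc(OTf)3 cat., MeCN, rt) alkylates an excess of unprotected 1 at one of its two equivalent free carbons (Friedel–Crafts benzylation), giving 2-{[2,6-bis(benzyloxy)-4-methoxy-3-methylphenyl]methyl}-4-methylbenzene-1,3,5-triol F3. Hydrogenolysis (H2, Pd/C) then removes both benzyl groups and gives 11, which is butyrylated as in step 7. The fallback sets out from 5 and 1 and returns at 11.

**Step 9.** What may go wrong: base-induced fragmentation and recombination of the bridge (a phenoxide expels the other ring and a quinone methide, and exchange gives symmetric dimers), and air oxidation of the polyphenoxide.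

Fallback: acid-catalysed transesterification (HCl in MeOH, 40 °C), in which the phenols stay protonated throughout and no phenoxide is formed. It sets out from 14 and returns at 15; no new compound arises (F0).

## Further compounds

F0 | step 8 | none | none
F1 | step 2 | 2,4,6-trimethoxy-3-methylbenzaldehyde | COc1cc(OC)c(C=O)c(OC)c1C
F2 | step 5 | [2,6-bis(benzyloxy)-4-methoxy-3-methylphenyl]methanol | OCc1c(OCc2ccccc2)c(C)c(OC)cc1OCc1ccccc1
F3 | step 5 | 2-{[2,6-bis(benzyloxy)-4-methoxy-3-methylphenyl]methyl}-4-methylbenzene-1,3,5-triol | Cc1c(O)cc(O)c(Cc2c(OCc3ccccc3)c(C)c(OC)cc2OCc2ccccc2)c1O
F0 | step 9 | none | none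
A1 | alternative 1 | 3-(benzyloxy)-4-{[2,4,6-tris(benzyloxy)-3-butanoyl-5-methylphenyl]methyl}cyclobut-2-en-1-one (racemic) | O=C1C=C(OCc2ccccc2)C1Cc1c(OCc2ccccc2)c(C)c(OCc2ccccc2)c(C(=O)CCC)c1OCc1ccccc1
A2 | alternative 1 | 1-methoxyprop-1-yne | CC#COC
A3 | alternative 1 | 1-{2,4,6-tris(benzyloxy)-3-[(6-benzyloxy-2-hydroxy-4-methoxy-3-methylphenyl)methyl]-5-methylphenyl}butan-1-one | CCCC(=O)c1c(OCc2ccccc2)c(C)c(OCc2ccccc2)c(Cc2c(O)c(C)c(OC)cc2OCc2ccccc2)c1OCc1ccccc1
A4 | alternative 2 | 6-{2-[2,4,6-tris(benzyloxy)-3-butanoyl-5-methylphenyl]ethyl}-4-methoxy-5-methyl-2H-pyran-2-one | COc1cc(=O)oc(CCc2c(OCc3ccccc3)c(C)c(OCc3ccccc3)c(C(=O)CCC)c2OCc2ccccc2)c1C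
A5 | alternative 2 | 1-{2,4,6-tris(benzyloxy)-3-[(2,6-dihydroxy-4-methoxy-3-methylphenyl)methyl]-5-methylphenyl}butan-1-one | CCCC(=O)c1c(OCc2ccccc2)c(C)c(OCc2ccccc2)c(Cc2c(O)c(C)c(OC)cc2O)c1OCc1ccccc1
A6 | alternative 3 | methyl 2-{[2,6-bis(benzyloxy)-3-butanoyl-4-methoxy-5-methylphenyl]methyl}-4-methyl-3,5,7-trioxodecanoate (mixture of stereoisomers and enol forms) | CCCC(=O)CC(=O)C(C)C(=O)C(Cc1c(OCc2ccccc2)c(C)c(OC)c(C(=O)CCC)c1OCc1ccccc1)C(=O)OC
A7 | alternative 3 | 1-{3-[(2,6-bis(benzyloxy)-3-butanoyl-4-methoxy-5-methylphenyl)methyl]-2,4,6-trihydroxy-5-methylphenyl}butan-1-one | CCCC(=O)c1c(O)c(C)c(O)c(Cc2c(OCc3ccccc3)c(C)c(OC)c(C(=O)CCC)c2OCc2ccccc2)c1O
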